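The carbocycle (C4a, C5–C8, C8a) is grown from a cyclopentane. Everything rests on a Mannich disconnection of C4a–C8a in a C5 ketone (N1–C8a–C4a–C5=O). An aza-Cope/Mannich cascade of the iminium ion from (1R,2R)-2-(benzylamino)-1-vinylcyclopentanol and (S)-2-silyloxypropanal inserts the vinyl carbon (C4a) into the cyclopentane, forms C3–C4 and C4a–C8a, closes a pyrrolidine and sets C3, C4a and C8a in one operation. A second ring expansion (aziridinium ion) turns the 2-(1-hydroxyethyl)pyrrolidine into the 2-methyl-3-oxygenated piperidine; the C5 ketone takes the side chain by Wittig reaction and hydrogenation; Mitsunobu esterification inverts C3.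

Key step: step 5

Remark: atoms carry the decahydroquinoline numbering of the target (N1, C2, C3, C4, C4a, C5–C8, C8a; side chain C1′–C8′) at every stage; aldehyde 6 is taken as a catalogue compound.

Step 1
Reactants: 1 (1R,2R)-2-aminocyclopentan-1-ol hydrochloride
Product: 2 N-[(1R,2R)-2-hydroxycyclopentyl]benzamide
Conditions: PhCOCl, NaOH (aq), CH2Cl2, 0 °C
Reagents that add atoms: benzoyl chloride, O=C(Cl)c1ccccc1
Why: Schotten–Baumann N-acylation is selective for the amine over the secondary alcohol and brings in the carbon that later becomes the N-benzyl group, without touching a stereocentre.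

Step 2
Reactants: 2 N-[(1R,2R)-2-hydroxycyclopentyl]benzamide
Product: 3 N-[(1R)-2-oxocyclopentyl]benzamide
Conditions: Dess–Martin periodinane, CH2Cl2, 0 °C to rt; used crude
Reagents that add atoms: none
Why: Dess–Martin oxidation of the secondary alcohol is neutral and base-free, so the α-amido stereocentre (the future C8a) should not enolise if the ketone is used at once.

Step 3
Reactants: 3 N-[(1R)-2-oxocyclopentyl]benzamide
Product: 4 N-[(1R,2R)-2-ethenyl-2-hydroxycyclopentyl]benzamide
Conditions: CH2=CHMgBr (3.5 equiv), CeCl3, THF, −78 °C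
Reagents that add atoms: vinylmagnesium bromide, C=C[Mg]Br
Why: In this organocerium-mediated Grignard 1,2-addition the first equivalent forms the amidate, which suppresses enolisation, and the vinyl group should add to the ketone face anti to the 2-amido group, which sets the carbinol centre with vinyl trans to nitrogen (a centre that only steers step 5 and is destroyed there).

Step 4
Reactants: 4 N-[(1R,2R)-2-ethenyl-2-hydroxycyclopentyl]benzamide
Product: 5 (1R,2R)-2-(benzylamino)-1-ethenylcyclopentan-1-ol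
Conditions: LiAlH4, THF, reflux; aqueous NaOH work-up
Reagents that add atoms: none
Why: LiAlH4 reduction of the secondary benzamide gives the N-benzyl secondary amine needed for iminium formation, while the tertiary allylic alkoxide and both stereocentres are left alone.

Step 5
Reactants: 5 (1R,2R)-2-(benzylamino)-1-ethenylcyclopentan-1-ol; 6 (2S)-2-{[tert-butyl(dimethyl)silyl]oxy}propanal
Product: 11 (2R,3aR,7aR)-1-benzyl-2-[(1S)-1-hydroxyethyl]octahydro-4H-indol-4-one, via oxazolidine 7 (not isolated), via iminium ion 8 (not isolated), via nine-membered enol iminium ion 9 (not isolated), via silyl ether ketone 10 (not isolated)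
Conditions: 6 (1.2 equiv), Na2SO4, toluene, rt; then camphorsulfonic acid (1.0 equiv), 80 °C; then HCl (1.5 M in MeOH), 40 °C
Reagents that add atoms: none
Why: Condensation of 5 with 6 gives the cis-fused oxazolidine 7, which acid opens to iminium ion 8; its cationic 2-aza-Cope ([3,3]) shift breaks the cyclopentane bond between the carbinol carbon and the nitrogen-bearing carbon and forms C3–C4 to give 9, transannular Mannich attack of C4a on C8a gives 10, and acidic methanolysis removes the silyl group. The closest known reaction type is the aza-Cope/Mannich ring-enlarging pyrrolidine annulation of 2-amino-1-alkenylcyclopentanols. The single Mannich bond closes the pyrrolidine in a 5-(enolexo)-endo-trig mode and the cyclohexanone in a 6-(enolendo)-exo-trig mode, so the cyclopentane takes up the vinyl carbon as C4a and becomes the six-membered ring with C5 as ketone. C3 is set in the [3,3] step by a chair array with the (E)-iminium ion and both cyclopentane bonds equatorial, which for the (1R,2R) amino alcohol should lead to (R) with the silyloxyethyl group cis to C8 and C5; C8a is re-formed with its original configuration because C4a bonds to the iminium face that the carbinol carbon has just left, and C4a follows from the cis ring fusion, which is also the stable arrangement of this epimerisable centre. The step needs chirality transfer and an intact aldehyde α-centre: the trans arrangement of nitrogen and vinyl makes the all-equatorial chair available, the bulky ring carbon on nitrogen enforces the (E)-iminium geometry, the Mannich closure is expected to outrun conformational inversion of 9, and forming the oxazolidine before the acid is added keeps the free α-silyloxy iminium ion short-lived.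

Step 6
Reactants: 12 (2R)-2-propyloxirane
Product: 13 (4R)-oct-7-en-4-ol
Conditions: CH2=CHCH2MgBr, CuI (10 mol %), THF, −30 to 0 °C
Reagents that add atoms: allylmagnesium bromide, C=CC[Mg]Br
Why: Copper-catalysed Grignard opening of the terminal epoxide takes place at the CH2 carbon (SN2), so the stereocentre of 12 is carried unchanged into C5′.

Step 7
Reactants: 13 (4R)-oct-7-en-4-ol
Product: 14 tert-butyl(dimethyl){[(4R)-oct-7-en-4-yl]oxy}silane
Conditions: TBSCl, imidazole, DMF, rt
Reagents that add atoms: tert-butyldimethylsilyl chloride, CC(C)(C)[Si](C)(C)Cl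
Why: Standard silylation protects the secondary alcohol against the ylide base and the later acylation and Mitsunobu conditions.

Step 8
Reactants: 14 tert-butyl(dimethyl){[(4R)-oct-7-en-4-yl]oxy}silane
Product: 16 tert-butyl{[(4R)-8-iodooctan-4-yl]oxy}dimethylsilane, via alkylborane 15 (not isolated)
Conditions: 9-BBN, THF, 0 °C to rt; then NaOMe, I2, MeOH, 0 °C to rt
Reagents that add atoms: iodine, II
Why: Anti-Markovnikov hydroboration followed by base-induced iodinolysis of the organoborane should give the primary iodide, because the primary B–C bond of 15 reacts faster than the secondary ring B–C bonds.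

Step 9
Reactants: 16 tert-butyl{[(4R)-8-iodooctan-4-yl]oxy}dimethylsilane
Product: 17 [(5R)-5-{[tert-butyl(dimethyl)silyl]oxy}octyl]triphenylphosphonium iodide
Conditions: PPh3, MeCN, reflux
Reagents that add atoms: triphenylphosphine, c1ccc(cc1)P(c1ccccc1)c1ccccc1
Why: SN2 quaternisation of triphenylphosphine by the primary iodide gives the Wittig salt.

Step 10
Reactants: 11 (2R,3aR,7aR)-1-benzyl-2-[(1S)-1-hydroxyethyl]octahydro-4H-indol-4-one; 17 [(5R)-5-{[tert-butyl(dimethyl)silyl]oxy}octyl]triphenylphosphonium iodide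
Product: 19 (1S)-1-[(2R,3aS,7aR)-1-benzyl-4-[(5R)-5-{[tert-butyl(dimethyl)silyl]oxy}octylidene]octahydro-1H-indol-2-yl]ethan-1-ol, via phosphonium ylide 18 (not isolated)
Conditions: 17 (3.3 equiv), KN(SiMe3)2 (3.1 equiv), THF, 0 °C; then 11, −78 to 60 °C
Reagents that add atoms: none
Why: Wittig olefination with the non-stabilised ylide should convert the C5 ketone into the exocyclic alkene (either alkene geometry serves), the carbinol being carried as its alkoxide or hemiketal alkoxide as in Wittig reactions of lactols, and salt-free ylide added cold should attack the carbonyl faster than it enolises C4a.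

Step 11
Reactants: 19 (1S)-1-[(2R,3aS,7aR)-1-benzyl-4-[(5R)-5-{[tert-butyl(dimethyl)silyl]oxy}octylidene]octahydro-1H-indol-2-yl]ethan-1-ol
Product: 22 (2R,3S,4aS,8aR)-1-benzyl-5-[(5R)-5-{[tert-butyl(dimethyl)silyl]oxy}octylidene]-2-methyldecahydroquinolin-3-ol, via aziridinium trifluoroacetate 20 (not isolated), via trifluoroacetate ester 21 (not isolated)
Conditions: (CF3CO)2O, THF, −78 °C to rt; Et3N, 100 °C (sealed tube); then NaOH (2.5 M aq), rt
Reagents that add atoms: trifluoroacetic anhydride (its trifluoroacetate returns the oxygen to C3), O=C(OC(=O)C(F)(F)F)C(F)(F)F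
Why: In this ring expansion of a 2-(1-hydroxyalkyl)pyrrolidine through an aziridinium ion, nitrogen displaces the trifluoroacetate with inversion at the carbinol carbon (which becomes C2, R), trifluoroacetate reopens 20 at the ring carbon with inversion (C3, S), and under thermodynamic control the six-membered ester 21 should prevail before hydrolysis.

Step 12
Reactants: 22 (2R,3S,4aS,8aR)-1-benzyl-5-[(5R)-5-{[tert-butyl(dimethyl)silyl]oxy}octylidene]-2-methyldecahydroquinolin-3-ol
Product: 24 tert-butyl (2R,3S,4aS,5S,8aR)-5-[(5R)-5-{[tert-butyl(dimethyl)silyl]oxy}octyl]-3-hydroxy-2-methyloctahydroquinoline-1(2H)-carboxylate, via secondary amine 23 (not isolated)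
Conditions: H2 (4 bar), Pd(OH)2/C, EtOH, rt; then Boc2O, Et3N, 50 °C
Reagents that add atoms: di-tert-butyl dicarbonate, CC(C)(C)OC(=O)OC(=O)OC(C)(C)C
Why: Heterogeneous hydrogenation should add hydrogen to the exocyclic alkene from the convex face of the cis-fused bicycle (the face of H4a and H8a), which sets C5 (S) with the chain cis to C4, while the same catalyst cleaves the N-benzyl group and the amine 23 is then converted into its carbamate.

Step 13
Reactants: 25 (2E,4E)-octa-2,4-dienal
Product: 26 (2E,4E)-octa-2,4-dienoic acid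
Conditions: NaClO2, NaH2PO4, 2-methylbut-2-ene, t-BuOH/H2O, 0 °C to rt
Reagents that add atoms: sodium chlorite, [Na+].[O-]Cl=O
Why: Pinnick oxidation converts the dienal into the acid without isomerising the (E,E)-diene.

Step 14
Reactants: 24 tert-butyl (2R,3S,4aS,5S,8aR)-5-[(5R)-5-{[tert-butyl(dimethyl)silyl]oxy}octyl]-3-hydroxy-2-methyloctahydroquinoline-1(2H)-carboxylate; 26 (2E,4E)-octa-2,4-dienoic acid
Product: 27 tert-butyl (2R,3R,4aS,5S,8aR)-5-[(5R)-5-{[tert-butyl(dimethyl)silyl]oxy}octyl]-2-methyl-3-{[(2E,4E)-octa-2,4-dienoyl]oxy}octahydroquinoline-1(2H)-carboxylate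
Conditions: 26 (1.5 equiv), PPh3, DIAD, toluene, 0 °C to rt
Reagents that add atoms: none
Why: In the Mitsunobu esterification the oxyphosphonium ion of the C3 alcohol is displaced by the dienoate in an SN2 step from the convex face, which inverts C3 from S to R and gives the cis relation of the C2 methyl and C3 acyloxy groups.

Step 15
Reactants: 27 tert-butyl (2R,3R,4aS,5S,8aR)-5-[(5R)-5-{[tert-butyl(dimethyl)silyl]oxy}octyl]-2-methyl-3-{[(2E,4E)-octa-2,4-dienoyl]oxy}octahydroquinoline-1(2H)-carboxylate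
Product: 28 (2R,3R,4aS,5S,8aR)-5-[(5R)-5-hydroxyoctyl]-2-methyldecahydroquinolin-3-yl (2E,4E)-octa-2,4-dienoate
Conditions: CF3CO2H/H2O (9:1), 0 °C to rt; NaHCO3 work-up
Reagents that add atoms: none
Why: Acidolysis should remove the Boc carbamate and the secondary silyl ether in one operation (carbamate cleavage and protodesilylation) while the dienoate ester and all stereocentres stay untouched.

Compound list
1 | (1R,2R)-2-aminocyclopentan-1-ol hydrochloride | O[C@@H]1CCC[C@H]1N.Cl | starting material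
2 | N-[(1R,2R)-2-hydroxycyclopentyl]benzamide | O[C@@H]1CCC[C@H]1NC(=O)c1ccccc1 | intermediate
3 | N-[(1R)-2-oxocyclopentyl]benzamide | O=C1CCC[C@H]1NC(=O)c1ccccc1 | intermediate
4 | N-[(1R,2R)-2-ethenyl-2-hydroxycyclopentyl]benzamide (vinyl trans to nitrogen) | C=C[C@]1(O)CCC[C@H]1NC(=O)c1ccccc1 | intermediate
5 | (1R,2R)-2-(benzylamino)-1-ethenylcyclopentan-1-ol | C=C[C@]1(O)CCC[C@H]1NCc1ccccc1 | intermediate
6 | (2S)-2-{[tert-butyl(dimethyl)silyl]oxy}propanal | C[C@H](O[Si](C)(C)C(C)(C)C)C=O | starting material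
7 | cis-fused N-benzyl oxazolidine from 5 and 6 (aminal carbon not defined), not isolated | C=C[C@]12CCC[C@H]1N(Cc1ccccc1)C(O2)[C@H](C)O[Si](C)(C)C(C)(C)C | intermediate
8 | N-benzyl iminium ion from 5 and 6, not isolated | C=C[C@]1(O)CCC[C@H]1[N+](Cc1ccccc1)=C[C@H](C)O[Si](C)(C)C(C)(C)C | intermediate
9 | nine-membered enol iminium ion, (2R)-1-benzyl-2-[(1S)-1-silyloxyethyl]-5-hydroxyazoninium with C4=C5 enol and C9=N1 iminium bonds, not isolated | C[C@H](O[Si](C)(C)C(C)(C)C)[C@H]1CC=C(O)CCCC=[N+]1Cc1ccccc1 | intermediate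
10 | (2R,3aR,7aR)-1-benzyl-2-[(1S)-1-{[tert-butyl(dimethyl)silyl]oxy}ethyl]octahydro-4H-indol-4-one, not isolated | C[C@H](O[Si](C)(C)C(C)(C)C)[C@H]1C[C@H]2C(=O)CCC[C@H]2N1Cc1ccccc1 | intermediate
11 | (2R,3aR,7aR)-1-benzyl-2-[(1S)-1-hydroxyethyl]octahydro-4H-indol-4-one (cis-fused, side chain cis to the carbocycle) | C[C@H](O)[C@H]1C[C@H]2C(=O)CCC[C@H]2N1Cc1ccccc1 | intermediate
12 | (2R)-2-propyloxirane | CCC[C@@H]1CO1 | starting material
13 | (4R)-oct-7-en-4-ol | CCC[C@@H](O)CCC=C | intermediate
14 | tert-butyl(dimethyl){[(4R)-oct-7-en-4-yl]oxy}silane | CCC[C@@H](O[Si](C)(C)C(C)(C)C)CCC=C | intermediate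
15 | 9-[(5R)-5-{[tert-butyl(dimethyl)silyl]oxy}octyl]-9-borabicyclo[3.3.1]nonane, not isolated | CCC[C@@H](O[Si](C)(C)C(C)(C)C)CCCCB1C2CCCC1CCC2 | intermediate
16 | tert-butyl{[(4R)-8-iodooctan-4-yl]oxy}dimethylsilane | CCC[C@@H](O[Si](C)(C)C(C)(C)C)CCCCI | intermediate
17 | [(5R)-5-{[tert-butyl(dimethyl)silyl]oxy}octyl]triphenylphosphonium iodide | CCC[C@@H](O[Si](C)(C)C(C)(C)C)CCCC[P+](c1ccccc1)(c1ccccc1)c1ccccc1.[I-] | intermediate
18 | [(5R)-5-{[tert-butyl(dimethyl)silyl]oxy}octylidene]triphenylphosphorane, not isolated | CCC[C@@H](O[Si](C)(C)C(C)(C)C)CCCC=P(c1ccccc1)(c1ccccc1)c1ccccc1 | intermediate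
19 | (1S)-1-[(2R,3aS,7aR)-1-benzyl-4-[(5R)-5-{[tert-butyl(dimethyl)silyl]oxy}octylidene]octahydro-1H-indol-2-yl]ethan-1-ol (alkene geometry not defined) | C[C@H](O)[C@H]1C[C@H]2C(=CCCC[C@H](O[Si](C)(C)C(C)(C)C)CCC)CCC[C@H]2N1Cc1ccccc1 | intermediate
20 | N-benzyl aziridinium trifluoroacetate bridging N1, C2 and C3, not isolated | C[C@@H]1[C@H]2C[C@H]3C(=CCCC[C@H](O[Si](C)(C)C(C)(C)C)CCC)CCC[C@H]3[N+]12Cc1ccccc1.[O-]C(=O)C(F)(F)F | intermediate
21 | (2R,3S,4aS,8aR)-1-benzyl-5-[(5R)-5-{[tert-butyl(dimethyl)silyl]oxy}octylidene]-2-methyldecahydroquinolin-3-yl trifluoroacetate, not isolated | O=C(O[C@H]1C[C@H]2C(=CCCC[C@H](O[Si](C)(C)C(C)(C)C)CCC)CCC[C@H]2N(Cc3ccccc3)[C@@H]1C)C(F)(F)F | intermediate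
22 | (2R,3S,4aS,8aR)-1-benzyl-5-[(5R)-5-{[tert-butyl(dimethyl)silyl]oxy}octylidene]-2-methyldecahydroquinolin-3-ol | O[C@H]1C[C@H]2C(=CCCC[C@H](O[Si](C)(C)C(C)(C)C)CCC)CCC[C@H]2N(Cc3ccccc3)[C@@H]1C | intermediate
23 | (2R,3S,4aS,5S,8aR)-5-[(5R)-5-{[tert-butyl(dimethyl)silyl]oxy}octyl]-2-methyldecahydroquinolin-3-ol, not isolated | O[C@H]1C[C@H]2[C@@H](CCCC[C@H](O[Si](C)(C)C(C)(C)C)CCC)CCC[C@H]2N[C@@H]1C | intermediate
24 | tert-butyl (2R,3S,4aS,5S,8aR)-5-[(5R)-5-{[tert-butyl(dimethyl)silyl]oxy}octyl]-3-hydroxy-2-methyloctahydroquinoline-1(2H)-carboxylate | O[C@H]1C[C@H]2[C@@H](CCCC[C@H](O[Si](C)(C)C(C)(C)C)CCC)CCC[C@H]2N(C(=O)OC(C)(C)C)[C@@H]1C | intermediate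
25 | (2E,4E)-octa-2,4-dienal | CCC/C=C/C=C/C=O | starting material
26 | (2E,4E)-octa-2,4-dienoic acid | CCC/C=C/C=C/C(=O)O | intermediate
27 | tert-butyl (2R,3R,4aS,5S,8aR)-5-[(5R)-5-{[tert-butyl(dimethyl)silyl]oxy}octyl]-2-methyl-3-{[(2E,4E)-octa-2,4-dienoyl]oxy}octahydroquinoline-1(2H)-carboxylate | CCC/C=C/C=C/C(=O)O[C@@H]1C[C@H]2[C@@H](CCCC[C@H](O[Si](C)(C)C(C)(C)C)CCC)CCC[C@H]2N(C(=O)OC(C)(C)C)[C@@H]1C | intermediate
28 | (2R,3R,4aS,5S,8aR)-5-[(5R)-5-hydroxyoctyl]-2-methyldecahydroquinolin-3-yl (2E,4E)-octa-2,4-dienoate | CCC/C=C/C=C/C(=O)O[C@@H]1C[C@H]2[C@@H](CCCC[C@H](O)CCC)CCC[C@H]2N[C@@H]1C | target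

Total step count: 15. Longest linear sequence: 10 steps (steps 1, 2, 3, 4, 5, 10, 11, 12, 14, 15, from 1).

Steps most likely to fail

Step 5. The [3,3] shift may run through the (Z)-iminium geometry or a boat array, so that the other iminium face is attacked and the hydroxyethyl group ends up on the convex face. The fallback sets out again from 5 and 6 under the step 5 conditions and carries this epimer forward, (2S,3aR,7aR)-1-benzyl-2-[(1S)-1-hydroxyethyl]octahydro-4H-indol-4-one F1. Wittig reaction with ylide 18 should give the alkene F2. The aziridinium ring expansion (step 11 conditions) would then give the (3R)-piperidinol F3 directly, and hydrogenation with Boc2O (step 12 conditions) the N-Boc (3R)-alcohol F4. F4 is acylated with retention by a Steglich esterification (26, EDC·HCl, DMAP, CH2Cl2) in place of the inverting Mitsunobu step, and the route is rejoined at 27.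

Step 10. Enolisation of the hindered ketone by the basic ylide (with epimerisation at C4a), or sequestration of the carbonyl as a hemiketal alkoxide, may outrun olefination. The fallback sets out from 11 and replaces the Wittig reaction by a Shapiro reaction. Condensation with 2,4,6-triisopropylbenzenesulfonyl hydrazide should give the hydrazone F5. n-BuLi (3.2 equiv, THF, −78 to 0 °C) should generate the C5 vinyllithium by deprotonation at the C6 methylene, and alkylation with iodide 16 the endocyclic C5=C6 alkene F6. Ring expansion under the step 11 conditions would give the piperidinol F7, and hydrogenation with Boc2O under the step 12 conditions (hydrogen again from the convex face) rejoins the route at 24.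

Step 14. Elimination towards the C3–C4 alkene or incomplete inversion may occur, because the SN2 attack at C3 is slowed by the neighbouring C2 methyl group and the carbamate. The fallback sets out from 24 and inverts C3 by oxidation and reduction. Dess–Martin oxidation should give the 3-ketone F8. Reduction with LiBH(s-Bu)3 (THF, −78 °C), hydride arriving on the face away from the axial C2 methyl group, should give the (3R)-alcohol F9. Steglich esterification with 26 (EDC·HCl, DMAP) then rejoins the route at 27.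

Further compounds
F1 | step 5 | (2S,3aR,7aR)-1-benzyl-2-[(1S)-1-hydroxyethyl]octahydro-4H-indol-4-one | C[C@H](O)[C@@H]1C[C@H]2C(=O)CCC[C@H]2N1Cc1ccccc1
F2 | step 5 | (1S)-1-[(2S,3aS,7aR)-1-benzyl-4-[(5R)-5-{[tert-butyl(dimethyl)silyl]oxy}octylidene]octahydro-1H-indol-2-yl]ethan-1-ol | C[C@H](O)[C@@H]1C[C@H]2C(=CCCC[C@H](O[Si](C)(C)C(C)(C)C)CCC)CCC[C@H]2N1Cc1ccccc1
F3 | step 5 | (2R,3R,4aS,8aR)-1-benzyl-5-[(5R)-5-{[tert-butyl(dimethyl)silyl]oxy}octylidene]-2-methyldecahydroquinolin-3-ol | O[C@@H]1C[C@H]2C(=CCCC[C@H](O[Si](C)(C)C(C)(C)C)CCC)CCC[C@H]2N(Cc3ccccc3)[C@@H]1C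
F4 | step 5 | tert-butyl (2R,3R,4aS,5S,8aR)-5-[(5R)-5-{[tert-butyl(dimethyl)silyl]oxy}octyl]-3-hydroxy-2-methyloctahydroquinoline-1(2H)-carboxylate | O[C@@H]1C[C@H]2[C@@H](CCCC[C@H](O[Si](C)(C)C(C)(C)C)CCC)CCC[C@H]2N(C(=O)OC(C)(C)C)[C@@H]1C
F5 | step 10 | 2,4,6-triisopropylbenzenesulfonylhydrazone of 11 | C[C@H](O)[C@H]1C[C@H]2C(=NNS(=O)(=O)c3c(C(C)C)cc(C(C)C)cc3C(C)C)CCC[C@H]2N1Cc1ccccc1
F6 | step 10 | (1S)-1-[(2R,3aS,7aR)-1-benzyl-4-[(5R)-5-{[tert-butyl(dimethyl)silyl]oxy}octyl]-2,3,3a,6,7,7a-hexahydro-1H-indol-2-yl]ethan-1-ol | C[C@H](O)[C@H]1C[C@H]2C(CCCC[C@H](O[Si](C)(C)C(C)(C)C)CCC)=CCC[C@H]2N1Cc1ccccc1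
F7 | step 10 | (2R,3S,4aS,8aR)-1-benzyl-5-[(5R)-5-{[tert-butyl(dimethyl)silyl]oxy}octyl]-2-methyl-1,2,3,4,4a,7,8,8a-octahydroquinolin-3-ol | O[C@H]1C[C@H]2C(CCCC[C@H](O[Si](C)(C)C(C)(C)C)CCC)=CCC[C@H]2N(Cc3ccccc3)[C@@H]1C
F8 | step 14 | tert-butyl (2R,4aS,5S,8aR)-5-[(5R)-5-{[tert-butyl(dimethyl)silyl]oxy}octyl]-2-methyl-3-oxooctahydroquinoline-1(2H)-carboxylate | O=C1C[C@H]2[C@@H](CCCC[C@H](O[Si](C)(C)C(C)(C)C)CCC)CCC[C@H]2N(C(=O)OC(C)(C)C)[C@@H]1C
F9 | step 14 | tert-butyl (2R,3R,4aS,5S,8aR)-5-[(5R)-5-{[tert-butyl(dimethyl)silyl]oxy}octyl]-3-hydroxy-2-methyloctahydroquinoline-1(2H)-carboxylate | O[C@@H]1C[C@H]2[C@@H](CCCC[C@H](O[Si](C)(C)C(C)(C)C)CCC)CCC[C@H]2N(C(=O)OC(C)(C)C)[C@@H]1C
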